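## Conventions and remarks

- ent-Kaurane locants (C1–C20) are used for every intermediate.
- Remark: the ligand (S)-t-BuPyOx and acrylate 17 are taken as commercial reagents.
- Remark: the enantiomeric purity set in step 4 is assumed to be raised, if needed, by crystallising acid 8.
- Remark: C15 of diol 27 is written with its hydroxyl syn to C7; either C15 epimer serves, since step 19 removes this centre.

## Analysis of the target

Ludongnin A (33) is a 6,7-seco-ent-kauranoid built around three quaternary carbons. Ring A (C1–C5, C10) carries a cis-fused γ-lactone (C4–C19–O–C6–C5). C10 is the spiro atom of a δ-lactone (C10–C20–O–C7–C8–C9). C8 and C13 are the bridgeheads of a bicyclo[3.2.1]octane made of ring C (C8, C9, C11, C12, C13, C14) and ring D (C8, C14, C13, C16, C15).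

There are seven stereocentres (4R, 5R, 8S, 9S, 10R, 11R, 13S); C4, C8 and C10 are quaternary and C10–C9–C8 are contiguous. On ring A, C19, C6 and C20 lie on one face and C18, H5 and C9 on the other. At C9 the bond to C11 points away from the C5 branch of C10, ring C is cis-fused to the δ-lactone, the C11 hydroxyl is equatorial on ring C, and the C15–C16 bridge lies on the face of H9.

The sensitive groups are the C15 ketone with its exocyclic C16=C17 methylene (a Michael acceptor), the β-keto lactone C15/C7 across the non-enolisable C8 (open to retro-Claisen cleavage), and the free C11 alcohol. The difficulty is to build the congested C8–C9–C10 array and the bicyclooctane without a ring B as template, and to place oxygen at C11 and C15 with the right configuration at C11.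

The strategy rests on one feature. C13 carries two identical two-carbon arms, C12–C11 and C16–C15, whose oxygenated ends are bonded to C9 and C8, the β- and α-carbons of the δ-lactone. Rings C and D can therefore both grow from one symmetric dialdehyde onto a C8=C9 unsaturated lactone.

## Retrosynthetic reasoning

**33 back to 27.** The C16=C17 methylene and the C15 ketone are removed first, because the enone is the most reactive part of the molecule. C8 is quaternary, so C16 is the only enolisable position of ketone 29 and a Mannich methylenation is regiochemically fixed. The C11 hydroxyl is masked as a silyl ether in 28–32 so that only C15 is oxidised. This leaves diol 27, which lacks only C17.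

**27 back to 25 (key disconnection).** The C9–C11 and C8–C15 bonds are cut, which opens rings C and D at once. They are cut there because both bonds join an oxygenated carbon to the enoate carbons, so a reductive radical–polar sequence can form them from aldehydes. What is gained is a precursor, dialdehyde 25, with no stereocentre outside ring A and the spiro carbon. The forward reaction has to set C8, C9, C11 and C13 and has to tell the two diastereotopic arms apart.

**25 back to 19 and 4.** The aldehydes are traced to terminal alkenes (23), which survive enolate and selenium chemistry. The C8=C9 double bond is traced to the saturated lactone 20 by selenoxide elimination. The C8–C14 bond is cut by enolate alkylation, because C8 is the only easily enolised CH2 of bis-lactone 19. This makes the route convergent; iodide 4 is achiral and symmetric and comes from malonate 1 through 2 and 3.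

**19 back to 16 and 17.** The C9–C10 bond and the lactone C7–O bond are cut together. A tertiary C10 radical released from spiro-epoxide 16 adds to acrylate 17, and the liberated C20 oxygen closes the δ-lactone. This is the step that creates the quaternary spiro centre; it must add the acrylate on the face of H5.

**16 back to 11.** The epoxide comes from the exocyclic alkene 15. Ketone 11 is a β-keto lactone and too acidic for ylide olefination. C20 is therefore attached by cross-coupling of enol triflate 12 as a silylmethyl group (13). Fluoride-induced loss of silicon then moves the double bond out of conjugation and re-sets C5 by protonation.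

**11 back to 9.** The C5–C6 bond is cut as an intramolecular acylation from a carbonate on the C19 oxygen (10). The tether solves the regiochemistry: C5 is the hindered α-position of the ketone, and only its enolate can reach the carbonate.

**9 back to 5 and 6.** C19 is traced to the ipso carbon of a phenyl group: reduction of acid 8, which comes from oxidative degradation of the arene in 7. The C4–C19 bond is cut as an asymmetric conjugate arylation of enone 5 with boronic acid 6. This sets C4, the only stereocentre that comes from a catalyst; all others are relayed from it.

## Alternatives that were turned down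

**Alternative 1: cationic pimarane-to-kaurane cascade on the seco scaffold.**
- Disconnection: C8–C14 and C12–C13. The bicyclooctane is traced to a six-membered ring in which C16 carries the C17 methyl and a C13=C14 vinyl group, and C8 is a spiro-epoxide with C7.
- Forward key step: a methylaluminium dichloride Lewis acid ionises the epoxide, the C8 cation is trapped by C14, C12 shifts from C16 to C13 and C17 loses a proton. The product is A1, the 16-ene tetracycle with a free C7 alcohol, a C11 methoxymethyl ether and a C20 silyl ether.
- For it: it follows the biosynthetic order, forms two C–C bonds, and delivers the C16=C17 methylene directly. On this point it is stronger than the chosen route, which needs a late methylenation.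
- Against it: without ring B nothing holds the vinyl group over the C8 cation. That cation sits next to the C7 alkoxyaluminium and can undergo a 1,2-hydride shift to the C7 aldehyde or lose a proton. The secondary C13 cation can be quenched before the 1,2-shift. The lactone and the acetal compete for the Lewis acid, and the acetal is acid-labile. A1 still lacks both carbonyls on C8: C7 must be oxidised and lactonised and C15 needs allylic oxidation, plus two deprotections. C9, C11 and a quaternary C16 must be set before the cascade.
- Comparison: the chosen route closes the same two rings from 25, which has no stereocentre in the side chain, puts oxygen on C11 and C15 in the key step, and runs under neutral conditions. It pays four end-game steps for the methylene.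

**Alternative 2: one-carbon insertion into a norbornene.**
- Disconnection: C9–C11 and C11–C12 are cut and C9–C12 restored, so ring C is traced to the five-membered ring of a lactone-fused norbornene.
- Forward key step: dibromocarbene, released thermally from a tribromoacetate salt, adds to C9=C12 and the dibromocyclopropane opens. The product is A2, the ring-expanded ketone with a C11 vinyl bromide and a C12 allylic bromide.
- For it: the norbornene can come from a Diels–Alder reaction, a dependable way to set C8 and C13. Carbene addition and opening are well behaved on norbornenes, and the C15 ketone is present from the start. On the reliability of the key step itself it is the stronger proposal.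
- Against it: C9=C12 is trisubstituted and next to spiro C10, and the thermal conditions meet a β-keto lactone. The main cost comes afterwards. In A2, C9 and C11 are sp2 carbons of a tetrasubstituted alkene, C11 bears bromine instead of oxygen, C12 bears a bromine that must go, and C16 bears a methyl that must be dehydrogenated. Each correction is a stereochemical or chemoselectivity problem; hydride delivery to a C11 ketone from the open face, for example, gives the axial alcohol.
- Comparison: the chosen route creates H9 and the C11 carbinol in the bond-forming event, at the right oxidation level.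

**Alternative 3: δ-lactone as tether for a ring C Diels–Alder reaction.**
- Disconnection: C8–C9 and C13–C14, with the C7–O–C20 ester as tether.
- Forward key step: heating the ester-tethered triene (2-silyloxy diene C9=C11–C12=C13 on C10; C8=C14 dienophile activated by the lactone carbonyl and a C15 thioester). The product is A3, the lactone-fused cyclohexene silyl enol ether with the C15 thioester.
- For it: esterification joins the two halves, the electron demand is matched, the tether fixes regiochemistry, and C8 and C9 are set in one concerted step. On convergence it is stronger than the linear build-up of 25.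
- Against it: the tether ester must adopt its disfavoured s-cis form for a six-membered lactone to close, which makes such cycloadditions sluggish. The new C8–C9 bond joins a carbon next to quaternary C10 to one that becomes quaternary. Facial selectivity rests on the small difference between the C1 and C5 branches at high temperature. The geminally activated dienophile polymerises easily. Ring D is still missing in A3: C16 must be attached to an unactivated C13 and to C15, and the C11 ketone must be reduced to the equatorial alcohol against the steric preference.
- Comparison: the chosen route closes both rings in one step and takes the C11 configuration from a cyclic transition state, not from a hydride reduction.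

Key step: step 17

## Route

Step 1
Reactants: 1 diethyl diallylmalonate
Product: 2 ethyl 2-allylpent-4-enoate
Conditions: LiCl, H2O, DMSO, 180 °C
Reagents that add atoms: none
Why: Krapcho dealkoxycarbonylation; chloride dealkylates one ester and the malonate half-ester loses CO2, leaving both alkenes untouched.

Step 2
Reactants: 2 ethyl 2-allylpent-4-enoate
Product: 3 2-allylpent-4-en-1-ol
Conditions: LiAlH4, Et2O, 0 °C to rt
Reagents that add atoms: none
Why: Hydride reduction of an ester to the primary alcohol; isolated alkenes are inert.

Step 3
Reactants: 3 2-allylpent-4-en-1-ol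
Product: 4 4-(iodomethyl)hepta-1,6-diene
Conditions: I2, PPh3, imidazole, CH2Cl2, 0 °C to rt
Reagents that add atoms: iodine, II
Why: Appel-type iodination of a primary alcohol through the alkoxyphosphonium salt (SN2).

Step 4
Reactants: 5 3-methylcyclohex-2-en-1-one; 6 phenylboronic acid
Product: 7 (R)-3-methyl-3-phenylcyclohexan-1-one
Conditions: Pd(OCOCF3)2 (5 mol%), (S)-t-BuPyOx (6 mol%), NH4PF6, H2O, ClCH2CH2Cl, 40 °C
Reagents that add atoms: none
Why: Asymmetric conjugate addition of an arylboronic acid to a β-substituted cyclic enone under divalent palladium catalysis; the tert-butyl group of the pyridine–oxazoline ligand blocks one enone face in the carbopalladation, which sets C4 (R), and water protonates the palladium enolate.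

Step 5
Reactants: 7 (R)-3-methyl-3-phenylcyclohexan-1-one
Product: 8 (R)-1-methyl-3-oxocyclohexane-1-carboxylic acid
Conditions: RuCl3·xH2O (cat.), NaIO4, CCl4/MeCN/H2O, rt
Reagents that add atoms: sodium periodate, [Na+].[O-]I(=O)(=O)=O; water, O
Why: RuO4 formed in situ degrades the arene to CO2 and leaves the ipso carbon as the carboxylic acid; the quaternary centre cannot epimerise and the ketone is inert.

Step 6
Reactants: 8 (R)-1-methyl-3-oxocyclohexane-1-carboxylic acid
Product: 9 (R)-3-(hydroxymethyl)-3-methylcyclohexan-1-one
Conditions: BH3·SMe2 (1.1 equiv), THF, −10 to 0 °C; MeOH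
Reagents that add atoms: none
Why: Chemoselective borane reduction; the acid is reduced through its acyloxyborane faster than borane adds to the ketone, provided the hydride is limited and the temperature kept low.

Step 7
Reactants: 9 (R)-3-(hydroxymethyl)-3-methylcyclohexan-1-one
Product: 10 methyl [(1R)-1-methyl-3-oxocyclohexyl]methyl carbonate
Conditions: ClCO2Me, pyridine, CH2Cl2, 0 °C
Reagents that add atoms: methyl chloroformate, COC(=O)Cl
Why: Acylation of the primary alcohol; the carbonate carbon is the future C6 and is now tethered through the C19 oxygen.

Step 8
Reactants: 10 methyl [(1R)-1-methyl-3-oxocyclohexyl]methyl carbonate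
Product: 11 (3aR,7aR)-3a-methylhexahydro-2-benzofuran-1,7-dione
Conditions: NaH (2.2 equiv), THF, 0 to 50 °C; AcOH
Reagents that add atoms: none
Why: Dieckmann-type intramolecular Claisen acylation; the ketone enolates equilibrate and only the C5 enolate can reach the carbonate carbonyl (5-exo-trig), the product being drained as its β-dicarbonyl enolate. C5 remains epimerisable and should settle as the cis-fused lactone, the trans-fused γ-lactone being strained.

Step 9
Reactants: 11 (3aR,7aR)-3a-methylhexahydro-2-benzofuran-1,7-dione
Product: 12 (3aR)-3a-methyl-1-oxo-1,3,3a,4,5,6-hexahydro-2-benzofuran-7-yl trifluoromethanesulfonate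
Conditions: (CF3SO2)2O, i-Pr2NEt, CH2Cl2, −78 °C
Reagents that add atoms: trifluoromethanesulfonic anhydride, O=S(=O)(OS(=O)(=O)C(F)(F)F)C(F)(F)F
Why: O-Sulfonylation of the enol of a β-keto lactone gives the conjugated (C5=C10) enol triflate.

Step 10
Reactants: 12 (3aR)-3a-methyl-1-oxo-1,3,3a,4,5,6-hexahydro-2-benzofuran-7-yl trifluoromethanesulfonate
Product: 13 (3aR)-3a-methyl-7-[(trimethylsilyl)methyl]-3a,4,5,6-tetrahydro-2-benzofuran-1(3H)-one
Conditions: Me3SiCH2MgCl, Pd(PPh3)4 (5 mol%), THF, 0 °C
Reagents that add atoms: (trimethylsilyl)methylmagnesium chloride, C[Si](C)(C)C[Mg]Cl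
Why: Kumada coupling; zerovalent palladium inserts readily into the vinylogous acyl triflate and the nucleophile has no β-hydrogen, so C20 is attached before the lactone carbonyl is attacked.

Step 11
Reactants: 13 (3aR)-3a-methyl-7-[(trimethylsilyl)methyl]-3a,4,5,6-tetrahydro-2-benzofuran-1(3H)-one
Product: 15 (3aR,7aS)-3a-methyl-7-methylidenehexahydro-2-benzofuran-1(3H)-one, via tetrabutylammonium dienolate 14 (not isolated)
Conditions: Bu4NF, AcOH, THF, −40 to 0 °C
Reagents that add atoms: none
Why: Fluoride-induced desilylation of a γ-silyl enoate releases the dienolate, and kinetic protonation at the α-carbon C5 leaves the double bond exocyclic (deconjugative protonation). The cis fusion (H5 cis to the C4 methyl) is expected because only that mode keeps the γ-lactone near planar; the acetic acid buffer prevents re-conjugation.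

Step 12
Reactants: 15 (3aR,7aS)-3a-methyl-7-methylidenehexahydro-2-benzofuran-1(3H)-one
Product: 16 spiro-epoxide of 15 across C10–C20 (both C10 epimers)
Conditions: mCPBA, NaHCO3, CH2Cl2, 0 °C
Reagents that add atoms: mCPBA (3-chloroperoxybenzoic acid), OOC(=O)c1cccc(Cl)c1
Why: Prilezhaev epoxidation of the 1,1-disubstituted alkene; the epoxide configuration is irrelevant because C10 becomes a planar radical in the next step.

Step 13
Reactants: 16 spiro-epoxide of 15 across C10–C20; 17 2,2,2-trifluoroethyl acrylate
Product: 19 (4R,5R,10R)-spiro bis-lactone (ring A with its cis-fused 6,19-γ-lactone joined at C10 to the saturated 7,20-δ-lactone), via hydroxy ester 18 (not isolated)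
Conditions: Cp2TiCl2, Zn, 2,4,6-collidine·HCl, 17 (5 equiv), THF, rt
Reagents that add atoms: none
Why: Nugent–RajanBabu reductive epoxide opening: trivalent titanium cleaves the epoxide to the tertiary C10 radical, which undergoes Giese addition to the acrylate; a second trivalent titanium reduces the α-ester radical, and the C20 alkoxide closes the δ-lactone on the activated trifluoroethyl ester. In the ring A chair C19 is axial and shields the lower face of C10, so the acrylate should enter from the face of H5 and C18, placing C9 trans and C20 cis to C6.

Step 14
Reactants: 19 (4R,5R,10R)-spiro bis-lactone; 4 4-(iodomethyl)hepta-1,6-diene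
Product: 20 C8-alkylated spiro bis-lactone carrying CH2CH(CH2CH=CH2)2 on C8 (both C8 epimers)
Conditions: LiN(SiMe3)2, THF, −78 °C; 4, HMPA, −78 to −20 °C
Reagents that add atoms: none
Why: Kinetic enolate alkylation; the amide base removes a proton from the accessible C8 methylene of the δ-lactone and not from the C5 methine, which is flanked by two quaternary carbons, and the enolate displaces the primary iodide (SN2).

Step 15
Reactants: 20 C8-alkylated spiro bis-lactone
Product: 23 C8=C9 unsaturated spiro bis-lactone carrying the 2-allylpent-4-enyl group on C8, via selenide 21 (not isolated), via selenoxide 22 (not isolated)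
Conditions: KN(SiMe3)2, THF, −78 °C; PhSeBr; then H2O2, pyridine, CH2Cl2, 0 °C to rt
Reagents that add atoms: none
Why: α-Selenenylation of the C8 enolate followed by selenoxide syn-elimination; a ring hydrogen on C9 is always cis to selenium, and elimination toward it gives the endocyclic conjugated lactone. The terminal alkenes are inert to H2O2.

Step 16
Reactants: 23 C8=C9 unsaturated spiro bis-lactone carrying the 2-allylpent-4-enyl group on C8
Product: 25 C8=C9 unsaturated spiro bis-lactone dialdehyde (C13 carries two CH2CHO arms), via bis-ozonide 24 (not isolated)
Conditions: O3, CH2Cl2, −78 °C (Sudan Red 7B end point); PPh3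
Reagents that add atoms: ozone, [O-][O+]=O
Why: Ozonolysis with reductive work-up; the two electron-rich monosubstituted alkenes react far faster than the electron-poor trisubstituted enoate, and the dye marks the end point. The dialdehyde is used at once.

Step 17
Reactants: 25 C8=C9 unsaturated spiro bis-lactone dialdehyde
Product: 27 tetracyclic 11,15-diol lacking C17 (4R,5R,8S,9S,10R,11R,13S; C15 hydroxyl syn to C7), via samarium enolate 26 (not isolated)
Conditions: SmI2 (THF, 3 equiv, slow addition), LiBr, t-BuOH, THF, −78 °C
Reagents that add atoms: none
Why: Divalent samarium (SmBr2 formed from SmI2 and LiBr) transfers one electron to an aldehyde, and the ketyl adds 6-endo-trig to C9, the β-carbon of the α-substituted unsaturated lactone, closing ring C (attack at C8 would leave an unstabilised radical). A second electron turns the C8 radical into a trivalent samarium enolate, which closes ring D by a 5-exo-trig aldol onto the other aldehyde; the closest known reaction type is the SmI2-mediated ketyl–olefin cyclisation onto unsaturated lactones with aldol capture of the samarium enolate. C9 is set because the ketyl approaches the alkene face opposite the C5 branch of spiro C10, the bulkier of the two ring A arms. C11 and C13 are set by a chair transition state that keeps the C9–C10 bond and the spare arm equatorial and the samarium-bound oxygen axial, where the metal can bridge to the lactone carbonyl; this choice between the two diastereotopic arms fixes C13. C8 follows because ring C can only be cis-fused to the lactone, so after a ring flip the now axial arm reaches C8 on the face of H9. C15 comes from the chelated aldolate and is erased in step 19. The step needs ketyl–olefin addition to outrun pinacol coupling of the two aldehydes and protonation of the enolate: slow addition keeps the ketyl concentration low, and tert-butanol is too weak an acid to quench the enolate before the intramolecular aldol. The saturated γ-lactone is not reduced under these conditions.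

Step 18
Reactants: 27 tetracyclic 11,15-diol lacking C17
Product: 28 11-O-tert-butyldimethylsilyl ether of 27 (C15 hydroxyl free)
Conditions: t-BuMe2SiCl, imidazole, DMF, rt
Reagents that add atoms: tert-butyldimethylsilyl chloride, CC(C)(C)[Si](C)(C)Cl
Why: Site-selective silylation; the equatorial C11 hydroxyl lies between a methine and a methylene, whereas the C15 hydroxyl is neopentyl-like next to quaternary C8 and hydrogen-bonded to the C7 carbonyl.

Step 19
Reactants: 28 11-O-tert-butyldimethylsilyl ether of 27
Product: 29 11-O-tert-butyldimethylsilyl 15-ketone
Conditions: DMP, CH2Cl2, rt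
Reagents that add atoms: none
Why: Dess–Martin oxidation of the secondary alcohol; the resulting β-keto lactone cannot enolise at C8 and the conditions are non-basic.

Step 20
Reactants: 29 11-O-tert-butyldimethylsilyl 15-ketone
Product: 32 11-O-tert-butyldimethylsilyl ludongnin A, via Mannich base 30 (not isolated), via ammonium iodide 31 (not isolated)
Conditions: LiN(SiMe3)2, THF, −78 °C; CH2=NMe2 I; then MeI; aq NaHCO3
Reagents that add atoms: Eschenmoser's salt (N,N-dimethylmethyleneiminium iodide), C=[N+](C)C.[I-]
Why: Mannich methylenation; C16 is the only enolisable position of the ketone, the lithium enolate adds to the iminium salt, and quaternisation followed by mild base eliminates trimethylamine to give the exocyclic enone.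

Step 21
Reactants: 32 11-O-tert-butyldimethylsilyl ludongnin A
Product: 33 ludongnin A
Conditions: HF·pyridine, THF, 0 °C to rt
Reagents that add atoms: none
Why: Acidic fluoride desilylation; it avoids the basic fluoride sources that would add to the enone or open the β-keto lactone.

## Compound list

1 | diethyl diallylmalonate | C=CCC(CC=C)(C(=O)OCC)C(=O)OCC | starting material
2 | ethyl 2-allylpent-4-enoate | C=CCC(CC=C)C(=O)OCC | intermediate
3 | 2-allylpent-4-en-1-ol | C=CCC(CC=C)CO | intermediate
4 | 4-(iodomethyl)hepta-1,6-diene | C=CCC(CC=C)CI | intermediate
5 | 3-methylcyclohex-2-en-1-one | CC1=CC(=O)CCC1 | starting material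
6 | phenylboronic acid | OB(O)c1ccccc1 | starting material
7 | (R)-3-methyl-3-phenylcyclohexan-1-one | O=C1CCC[C@@](C)(c2ccccc2)C1 | intermediate
8 | (R)-1-methyl-3-oxocyclohexane-1-carboxylic acid | O=C1CCC[C@@](C)(C(=O)O)C1 | intermediate
9 | (R)-3-(hydroxymethyl)-3-methylcyclohexan-1-one | O=C1CCC[C@@](C)(CO)C1 | intermediate
10 | methyl [(1R)-1-methyl-3-oxocyclohexyl]methyl carbonate | O=C1CCC[C@@](C)(COC(=O)OC)C1 | intermediate
11 | (3aR,7aR)-3a-methylhexahydro-2-benzofuran-1,7-dione (cis-fused ring A keto lactone; C4 R, C5 R) | O=C1CCC[C@@]2(C)COC(=O)[C@@H]12 | intermediate
12 | (3aR)-3a-methyl-1-oxo-1,3,3a,4,5,6-hexahydro-2-benzofuran-7-yl trifluoromethanesulfonate | O=C1OC[C@]2(C)CCCC(OS(=O)(=O)C(F)(F)F)=C12 | intermediate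
13 | (3aR)-3a-methyl-7-[(trimethylsilyl)methyl]-3a,4,5,6-tetrahydro-2-benzofuran-1(3H)-one | O=C1OC[C@]2(C)CCCC(C[Si](C)(C)C)=C12 | intermediate
14 | tetrabutylammonium dienolate of 15 (C6 oxido, C5=C6 and C10=C20 double bonds) | C=C1CCC[C@@]2(C)COC([O-])=C12.CCCC[N+](CCCC)(CCCC)CCCC | intermediate (not isolated)
15 | (3aR,7aS)-3a-methyl-7-methylidenehexahydro-2-benzofuran-1(3H)-one (cis-fused; H5 cis to the C4 methyl) | C=C1CCC[C@@]2(C)COC(=O)[C@@H]12 | intermediate
16 | spiro-epoxide of 15 across C10–C20 (C4 and C5 as in 15; both C10 epimers) | C1OC12CCC[C@@]3(C)COC(=O)[C@@H]23 | intermediate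
17 | 2,2,2-trifluoroethyl acrylate | C=CC(=O)OCC(F)(F)F | starting material
18 | hydroxy ester: 2,2,2-trifluoroethyl 3-(C10)-propanoate with C20 hydroxymethyl cis to C6 (C10 R) | FC(F)(F)COC(=O)CC[C@]1(CO)CCC[C@@]2(C)COC(=O)[C@H]21 | intermediate (not isolated)
19 | (4R,5R,10R)-spiro bis-lactone: ring A 6,19-γ-lactone spiro at C10 to the saturated 7,20-δ-lactone | O=C1CC[C@@]2(CCC[C@@]3(C)COC(=O)[C@H]32)CO1 | intermediate
20 | C8-alkylated spiro bis-lactone, C8 bearing CH2CH(CH2CH=CH2)2 (both C8 epimers) | C=CCC(CC=C)CC1C[C@@]2(CCC[C@@]3(C)COC(=O)[C@H]32)COC1=O | intermediate
21 | C8 phenylselenide of 20 | C=CCC(CC=C)CC1([Se]c2ccccc2)C[C@@]3(CCC[C@@]4(C)COC(=O)[C@H]43)COC1=O | intermediate (not isolated)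
22 | C8 phenylselenoxide of 20 | C=CCC(CC=C)CC1([Se](=O)c2ccccc2)C[C@@]3(CCC[C@@]4(C)COC(=O)[C@H]43)COC1=O | intermediate (not isolated)
23 | C8=C9 unsaturated spiro bis-lactone with the 2-allylpent-4-enyl group on C8 | C=CCC(CC=C)CC1=C[C@@]2(CCC[C@@]3(C)COC(=O)[C@H]32)COC1=O | intermediate
24 | bis-ozonide of 23 (two 1,2,4-trioxolanes) | O1OCOC1CC(CC1OCOO1)CC1=C[C@@]2(CCC[C@@]3(C)COC(=O)[C@H]32)COC1=O | intermediate (not isolated)
25 | C8=C9 unsaturated spiro bis-lactone dialdehyde (key-step precursor) | O=CCC(CC=O)CC1=C[C@@]2(CCC[C@@]3(C)COC(=O)[C@H]32)COC1=O | intermediate
26 | ring C samarium enolate (C9, C11, C13 set; C8 enolate; second aldehyde intact) | O=CC[C@H]1CC2=C(O[Sm](Br)Br)OC[C@]3(CCC[C@@]4(C)COC(=O)[C@H]43)[C@@H]2[C@H](O[Sm](Br)Br)C1 | intermediate (not isolated)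
27 | tetracyclic 11,15-diol lacking C17 (4R,5R,8S,9S,10R,11R,13S; C15 hydroxyl syn to C7) | C1[C@H](O)[C@]23C[C@H]1C[C@@H](O)[C@H]2[C@@]1(CCC[C@@]2(C)COC(=O)[C@H]21)COC3=O | intermediate
28 | 11-O-tert-butyldimethylsilyl ether of 27 | C1[C@H](O)[C@]23C[C@H]1C[C@@H](O[Si](C)(C)C(C)(C)C)[C@H]2[C@@]1(CCC[C@@]2(C)COC(=O)[C@H]21)COC3=O | intermediate
29 | 11-O-tert-butyldimethylsilyl 15-ketone | C1C(=O)[C@]23C[C@H]1C[C@@H](O[Si](C)(C)C(C)(C)C)[C@H]2[C@@]1(CCC[C@@]2(C)COC(=O)[C@H]21)COC3=O | intermediate
30 | C16 dimethylaminomethyl ketone (Mannich base; C16 epimers) | CN(C)CC1C(=O)[C@]23C[C@H]1C[C@@H](O[Si](C)(C)C(C)(C)C)[C@H]2[C@@]1(CCC[C@@]2(C)COC(=O)[C@H]21)COC3=O | intermediate (not isolated)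
31 | C16 trimethylammoniomethyl ketone iodide | C[N+](C)(C)CC1C(=O)[C@]23C[C@H]1C[C@@H](O[Si](C)(C)C(C)(C)C)[C@H]2[C@@]1(CCC[C@@]2(C)COC(=O)[C@H]21)COC3=O.[I-] | intermediate (not isolated)
32 | 11-O-tert-butyldimethylsilyl ludongnin A | C=C1C(=O)[C@]23C[C@H]1C[C@@H](O[Si](C)(C)C(C)(C)C)[C@H]2[C@@]1(CCC[C@@]2(C)COC(=O)[C@H]21)COC3=O | intermediate
33 | ludongnin A (4R,5R,8S,9S,10R,11R,13S) | C=C1C(=O)[C@]23C[C@H]1C[C@@H](O)[C@H]2[C@@]1(CCC[C@@]2(C)COC(=O)[C@H]21)COC3=O | target

## Step count and least certain steps

Total step count: 21. Longest linear sequence: 18 (steps 4–21); steps 1–3 make iodide 4 for the convergent alkylation.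

**Step 17 (key step).** The most likely failure is intramolecular pinacol coupling of the two 1,5-related aldehydes to a cyclopentanediol, because both carbonyls are reduced as easily as each other and the 6-endo addition has to reach a β-carbon next to the spiro centre. Protonation of the samarium enolate before the aldol and simple reduction of an aldehyde are the other leaks.

Fallback: set out from 23 and never have two aldehydes present. Ozonolysis with one equivalent of ozone (recovering 23) should give the mono-aldehyde F1 as both C13 epimers. SmI2 with t-BuOH should then give the ketyl–olefin cyclisation alone; the enolate is protonated and the ring C alcohol F2 is obtained from the epimer whose spare allyl arm can sit equatorial. The other epimer is lost, which is the price of giving up the symmetry. Silylation gives F3. LiN(SiMe3)2 followed by CBr4 gives the α-bromo lactone F4. Ozonolysis of the remaining alkene gives the bromo aldehyde F5. An intramolecular Reformatsky aldol with SmI2 closes ring D and comes back to the route at 28 (either C15 epimer is oxidised to 29 in step 19).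

**Step 13.** The tertiary C10 radical may be captured by a second equivalent of trivalent titanium before it meets the acrylate, giving deoxygenated or allylic alcohol products, because both epoxide-derived radicals and the reductant are present in quantity.

Fallback: set out from 16 and form the same bond by polar chemistry. A Lewis acid (BF3·OEt2) should rearrange the epoxide to the C10 aldehyde F6 by hydride shift. Base-catalysed Michael addition of its enolate to methyl acrylate, on the same open face, gives the quaternary aldehyde ester F7. NaBH4 reduces the aldehyde to the hydroxy ester F8, which lactonises with acid and comes back at 19.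

**Step 15.** The selenoxide may eliminate toward C14 and give the exocyclic alkylidene lactone, since C8 then has hydrogens on both neighbouring carbons; selenenylation at C5 is a lesser risk.

Fallback: set out from 19 and introduce the double bond before the side chain. Selenenylation of 19 gives selenide F9, oxidation gives selenoxide F10, and elimination, now possible only toward C9, gives the unsaturated lactone F11. Iodine and pyridine give the α-iodo lactone F12. Negishi coupling with the alkylzinc iodide F13, made from 4 and zinc, under zerovalent palladium catalysis, comes back at 23.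

**Step 18.** Silylation may occur at C15 as well as or instead of C11, because the site selectivity rests on a steric difference between two secondary alcohols.

Fallback: set out from 27 and use a silyl relay. Et3SiCl caps the more reactive hydroxyl; if that is C15 the product is F14. t-BuMe2SiOSO2CF3 then silylates C11 to give F15, and PPTS in methanol removes only the triethylsilyl group, coming back at 28. If neither hydroxyl is preferred, the stepwise sequence given for step 17 delivers 28 with the two oxygens already told apart.

**Step 11.** The dienolate may be protonated at the γ-carbon C20, which restores the conjugated lactone, or on the face that gives the trans-fused lactone; 15 may also re-conjugate under basic fluoride.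

Fallback: set out from 11 and methylenate the ketone directly under non-basic conditions with Zn/CH2Br2/TiCl4 (Takai–Lombardo), coming back at 15. C5 is then never turned into a dienolate and keeps the cis fusion of 11. No new compound is made.

**Step 6.** Reduction of the ketone may compete with that of the acid, because the acid is α-quaternary and the ketone unhindered.

Fallback: set out from 8, reduce both groups with LiAlH4 to the diol F16, and oxidise only the secondary alcohol with NaOCl in acetic acid, coming back at 9.

## Further compounds

F1 | step 17 | mono-aldehyde from 23 (one allyl arm cleaved; both C13 epimers) | C=CCC(CC=O)CC1=C[C@@]2(CCC[C@@]3(C)COC(=O)[C@H]32)COC1=O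
F2 | step 17 | ring C alcohol lactone with spare allyl arm (C9, C11, C13 as in 27; C8 epimers) | C=CC[C@H]1CC2C(=O)OC[C@]3(CCC[C@@]4(C)COC(=O)[C@H]43)[C@@H]2[C@H](O)C1
F3 | step 17 | 11-O-tert-butyldimethylsilyl ether of F2 | C=CC[C@H]1CC2C(=O)OC[C@]3(CCC[C@@]4(C)COC(=O)[C@H]43)[C@@H]2[C@H](O[Si](C)(C)C(C)(C)C)C1
F4 | step 17 | C8 bromo lactone from F3 | C=CC[C@H]1CC2(Br)C(=O)OC[C@]3(CCC[C@@]4(C)COC(=O)[C@H]43)[C@@H]2[C@H](O[Si](C)(C)C(C)(C)C)C1
F5 | step 17 | C8 bromo lactone aldehyde from F4 | O=CC[C@H]1CC2(Br)C(=O)OC[C@]3(CCC[C@@]4(C)COC(=O)[C@H]43)[C@@H]2[C@H](O[Si](C)(C)C(C)(C)C)C1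
F6 | step 13 | C10 aldehyde from epoxide rearrangement (C10 epimers) | O=CC1CCC[C@@]2(C)COC(=O)[C@@H]12
F7 | step 13 | C10 quaternary aldehyde methyl ester (Michael adduct) | COC(=O)CC[C@]1(C=O)CCC[C@@]2(C)COC(=O)[C@H]21
F8 | step 13 | C20 hydroxy methyl ester | COC(=O)CC[C@]1(CO)CCC[C@@]2(C)COC(=O)[C@H]21
F9 | step 15 | C8 phenylselenide of 19 | O=C1C([Se]c2ccccc2)C[C@@]3(CCC[C@@]4(C)COC(=O)[C@H]43)CO1
F10 | step 15 | C8 phenylselenoxide of 19 | O=C1C([Se](=O)c2ccccc2)C[C@@]3(CCC[C@@]4(C)COC(=O)[C@H]43)CO1
F11 | step 15 | C8=C9 unsaturated spiro bis-lactone without side chain | O=C1C=C[C@@]2(CCC[C@@]3(C)COC(=O)[C@H]32)CO1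
F12 | step 15 | C8 iodo C8=C9 unsaturated spiro bis-lactone | O=C1C(I)=C[C@@]2(CCC[C@@]3(C)COC(=O)[C@H]32)CO1
F13 | step 15 | (2-allylpent-4-enyl)zinc iodide | C=CCC(CC=C)C[Zn]I
F14 | step 18 | 15-O-triethylsilyl ether of 27 | C1[C@H](O[Si](CC)(CC)CC)[C@]23C[C@H]1C[C@@H](O)[C@H]2[C@@]1(CCC[C@@]2(C)COC(=O)[C@H]21)COC3=O
F15 | step 18 | 11-O-tert-butyldimethylsilyl 15-O-triethylsilyl bis-ether of 27 | C1[C@H](O[Si](CC)(CC)CC)[C@]23C[C@H]1C[C@@H](O[Si](C)(C)C(C)(C)C)[C@H]2[C@@]1(CCC[C@@]2(C)COC(=O)[C@H]21)COC3=O
F0 | step 11 | none | none
F16 | step 6 | (3R)-3-(hydroxymethyl)-3-methylcyclohexan-1-ol (C1 epimers) | OC1CCC[C@@](C)(CO)C1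
A1 | alternative 1 | 16-ene tetracycle with free C7 alcohol, C11 methoxymethyl ether and C20 silyl ether (δ-lactone still open) | C=C1C[C@]2(CO)C[C@H]1C[C@@H](OCOC)[C@H]2[C@@]1(CCC[C@@]2(C)COC(=O)[C@H]21)CO[Si](C)(C)C(C)(C)C
A2 | alternative 2 | ring-expanded ketone with C11 vinyl bromide and C12 allylic bromide | C[C@H]1C(=O)[C@]23C[C@H]1[C@@H](Br)C(Br)=C2[C@@]1(CCC[C@@]2(C)COC(=O)[C@H]21)COC3=O
A3 | alternative 3 | lactone-fused cyclohexene silyl enol ether with C15 thioester | CCSC(=O)[C@]12CCC=C(O[Si](C)(C)C(C)(C)C)[C@H]1[C@@]3(CCC[C@@]4(C)COC(=O)[C@H]43)COC2=O
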